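The target forms when partner meets intermediate C, so I follow how much partner each substrate charge leaves for that last step.

    substrate + partner ⇌ intermediate A (K1 = 3.0 /M, k1 = 0.14 /M/s)
    intermediate A ⇌ intermediate B (K2 = 2.9, k2 = 0.017 /s)
    substrate + partner → intermediate C (k3 = 0.43 /M/s)
    partner + intermediate A → side product (k4 = 0.33 /M/s)
    partner + intermediate C → target (k5 = 0.036 /M/s)
    2 substrate → self-condensation product (k6 = 0.048 /M/s)

common to all: partner 0.132 M; time 20 s
- delta: substrate 0.050 M
- beta: substrate 0.080 M
- zeta: substrate 0.12 M
- theta: substrate 0.15 M
- alpha: substrate 0.25 M

- [target] at the end for delta, beta, zeta, theta, alpha, in this order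
- the shape of the row from first to last (falls, then rises / rises all the way / hardly changes / falls all the way / rises, then falls)

Substrate takes partner by two forward paths, and I add their constants, setting aside the way back of step 1: 0.570 /M/s. Partner is charged alike in every flask, so I let substrate fade at d times 0.132 M in each. Over 20 s that fading gives a working time of 10.3 s, the time substrate would need at its full charge to do the same work on partner, about half of the run. Partner loss then becomes pseudo-first-order, and the share of partner left is exp(−d × charge × working time).

The last step runs at k5 times c_partner times c_intermediate C. I take c_intermediate C as a fixed share of the charge, so c_target should follow charge times partner left.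

| Flask | Substrate charged | Partner left, reckoned | Charge × partner left |
|---|---|---|---|
| delta | 0.050 M | 74.6% | 0.0372 M |
| beta | 0.080 M | 62.5% | 0.0499 M |
| zeta | 0.12 M | 49.4% | 0.0592 M |
| theta | 0.15 M | 41.5% | 0.0620 M |
| alpha | 0.25 M | 23.0% | 0.0573 M |

Reading down, the last column grows as far as theta. From theta to alpha the column drops. Charge times partner left peaks at a charge of one over d times the working time, 0.170 M. I commit to a rise and then a fall, with the turn there. My reckoning gives this shape but no value of c_target in M.

The forecast gives 0.0012 M, 0.0016 M, 0.0019 M, 0.0019 M and 0.0017 M, with the shape "rises, then falls", on the ground that “substrate has used up so much partner early on”.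

The simulation gives 0.00123 M, 0.00163 M, 0.00191 M, 0.00200 M and 0.00192 M, so the row rises, then falls. The forecast stands within its margin, though its alpha value lies below the flask's. The row turns at a substrate charge of 0.18 M, read from the runs, and my turning charge is 0.170 M. For theta, the working time of 10.3 s gives 41.5% partner left, and theta holds 38% at 20.0 s. For alpha it gives 23.0%, and alpha holds 20% at 20.0 s.

Its constants are invented; the rest is arithmetic.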